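## Analysis of the target

Target 17 is a 19-membered macrocyclic bis(bibenzyl) in which four benzene rings are joined in the order ring A–O–ring B–CH2CH2 (bridge 1)–ring C–O–ring D–CH2CH2 (bridge 2)–ring A. Ring B is a para-phenylene and ring D a meta-phenylene, so the two halves are not related by symmetry and each bridge and each ether has to be made on purpose. Ring A carries hydroxyls at positions 1 and 6, the ether oxygen to ring B at position 5 and bridge 2 at position 3. Ring C carries bridge 1 at position 1, hydroxyls at positions 3 and 4 and the ether oxygen to ring D at position 5. There is no stereocentre, and the large ring is taken to be conformationally mobile. The sensitive groups are the two catechols, which oxidise to ortho-quinones in air, fastest as phenoxides, so they should be released last and under non-oxidising conditions. The difficulties are the ring closure and the three contiguous oxygens on rings A and C, which play three different roles (aryl ether, central hydroxyl, outer hydroxyl). The strategy rests on the fact that each outer hydroxyl carbon (position 1 of ring A, position 3 of ring C) is ortho to the central oxygen (position 6 of ring A, position 4 of ring C), whose other ortho carbon (position 5 in both rings) is blocked by the aryl ether. A directing group on the central oxygen can therefore reach only the carbon where the last oxygen is wanted. Without those two oxygens, rings A and C have the substitution pattern of isovanillin 1.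

## Retrosynthetic reasoning

**17 to 16.** The last disconnection removes only the two carbamoyl groups from the central oxygens. Nothing skeletal is cut. The catechols are thus set free in the final operation, by a reductive, non-oxidising cleavage.

**16 to 13 (key disconnection).** The C–O bonds at position 1 of ring A and position 3 of ring C are cut, leaving C–H. These are the only ring hydrogens ortho to the carbamate-bearing carbons, because the other ortho carbon carries the aryl ether. The forward reaction is a double ortho-lithiation directed by the carbamates, capture of both aryllithiums by a borate ester (via 14 and 15), and oxidation of the two C–B bonds to C–O. The gain is that rings A and C become isovanillin-type rings. The ether oxygen has the same ortho environment with or without the third oxygen, so the gain is not steric. It lies in drawing both rings from 1 and in letting the structure dictate the site of the last oxygen. The price is the carbamate installation and removal.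

**13 to 12 to 11.** These are functional-group changes on the central oxygens: carbamate back to phenol, phenol back to methyl ether. The methyl ethers are what 1 supplies and they pass unchanged through the copper and palladium steps. The carbamates are put on only after the ring is closed, so they never meet ylide base or hot aqueous phosphate.

**11 to 9.** The macrocycle is opened at the bond between ring D and the adjacent CH2 of bridge 2. This is an sp2–sp3 bond with no ortho substituent on either side, far from the crowded ether regions. Forward, the vinyl group on ring A of 9 is hydroborated (to 10) and the alkylborane is coupled under palladium catalysis with the chloride on ring D. The chloride is placed on ring D because a meta-aryloxy chloride adds to palladium more readily than a para-aryloxy one, and because it survives the earlier coupling of a bromide.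

**9 to 8, and 8 to 4 plus 6.** The vinyl group of 9 comes from the aldehyde of 8 by methylenation. Compound 8 is cut at the bond between ring B and the CH2 of bridge 1, which gives styrene 4 (rings C and D) and bromo aldehyde 6 (rings A and B). The forward reaction is the same hydroboration and cross-coupling, now intermolecular (via 7). The bromide on ring B reacts and the chloride on ring D does not. The aldehyde of 6 is the masked vinyl group for the later ring closure.

**4 to 3 to 1 plus 2, and 6 to 1 plus 5.** Both diaryl ether bonds are cut on the side of the halogenated ring. Each forms by copper-mediated O-arylation of the free hydroxyl of 1 with an arylboronic acid (2 or 5) at room temperature, which leaves the aldehyde and the halogens untouched. Methylenation of 3 gives 4. Both halves of the molecule thus start from 1.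

## Alternatives that were turned down

**Alternative 1:** Ring A is not bought but built. The bonds between positions 3 and 4 and between positions 1 and 2 of ring A are formed in a [4+2] cycloaddition of 3-(4-bromophenoxy)-4-methoxyfuran A2 with methyl propiolate A3. The oxygen-bridged adduct A4 is opened by acid, and the bridge oxygen becomes the hydroxyl of methyl 3-(4-bromophenoxy)-5-hydroxy-4-methoxybenzoate A1.
- For: A1 has the three oxygens of ring A already differentiated, an ester at position 3 for bridge 2 and a bromide on ring B for bridge 1. On this point it is stronger than the chosen route, which needs demethylation, carbamoylation and cleavage to reach the same pattern.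
- Against: the two β-oxygens of A2 differ only as methoxy and aryloxy. Neither the orientation of A3 across the two α-carbons nor the direction in which the bridge of A4 opens is strongly biased, and the wrong orientation gives a salicylate. A2 is not a catalogue compound and would cost several steps. The sequence also solves ring A only; ring C, with its meta-phenylene partner, would need a second pass or a different answer.
- Comparison: the chosen route treats both rings in one operation from a commodity aldehyde, with regiochemistry fixed by a blocked ortho position and not by a small electronic difference.

**Alternative 2:** The ether bond between the ring B oxygen and position 5 of ring A is made last and closes the 19-membered ring. The seco bis(halophenol) A6 is oxidised with Tl(NO3)3. The oxygen of the dichlorophenol (ring B) attacks a bromine-bearing carbon of the oxidised dibromophenol (ring A) to give dienone A7, and zinc reduction re-aromatises it to the macrocycle A5.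
- For: the ether and the ring form together, the central hydroxyl of ring A appears free, and the remaining bromine at position 1 marks the carbon for the outer hydroxyl. The site of the last oxygen is then fixed by construction and not by a C–H selectivity, which is stronger than the chosen route on that point.
- Against: for this target A5 still needs the bromide turned into a hydroxyl and two chlorines removed from ring B, which is unsubstituted in the target. Four halogens are introduced to make one bond. The oxidant has to pick the dibromophenol in the presence of the trioxygenated ring C and the aryl ether ring D, both electron-rich. A ring closure through a cationic intermediate is harder to predict than a palladium-mediated C–C coupling. Ring C must still be bought or made with three differentiated oxygens, and the reagent is a stoichiometric, toxic thallium salt.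
- Comparison: the chosen route closes the ring at an unhindered carbon–carbon bond and keeps the delicate chemistry for a step whose selectivity is enforced by a directing group.

**Alternative 3:** Ring B is constructed. The aryl ethynyl ether A9 of the ring A phenol adds across the diene of methyl coumalate A10, the bicyclic lactone extrudes CO2, and the bonds between positions 1 and 2 and between positions 5 and 6 of ring B are formed. The product is the methyl 4-aryloxybenzoate A8, which holds rings A, B and D.
- For: the polarised alkyne and the electron-poor pyranone combine in a defined orientation, ester para to ether. The ether oxygen is carried in on ring A, so no O-arylation next to an ortho substituent is needed. That is an elegant answer to the ether problem. The chosen route answers it more plainly, with a room-temperature copper coupling on a phenol that has a single ortho substituent.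
- Against: ring B is a bare para-phenylene, among the cheapest building blocks, and building it by cycloaddition spends steps on an unfunctionalised ring. Aryl ethynyl ethers need several steps to prepare and are prone to hydration and polymerisation. The ester of A8 needs further steps to become bridge 1. Ring A in A8 already carries three differentiated oxygens, so the main problem is only moved back to an earlier building block. The second ether and the ring closure remain to be done.
- Comparison: the chosen route is shorter to the macrocycle and uses the rings as they are sold.

Key step: step 9

Remark on the chemistry: the target has no stereocentre and the 19-membered ring is assumed to be conformationally mobile, so no stereochemical element has to be controlled.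

## Route

Step 1
Reactants: 1 isovanillin (3-hydroxy-4-methoxybenzaldehyde); 2 3-chlorophenylboronic acid
Product: 3 3-(3-chlorophenoxy)-4-methoxybenzaldehyde
Conditions: 2 (2 equiv), Cu(OAc)2 (1 equiv), pyridine, 4 Å MS, CH2Cl2, air, rt
Reagents that add atoms: none
Why: Chan–Lam O-arylation: the aryl group passes from boron to the divalent copper phenoxide, and C–O reductive elimination from trivalent copper should give the diaryl ether; at room temperature the aldehyde and the C–Cl bond are not touched.

Step 2
Reactants: 3 3-(3-chlorophenoxy)-4-methoxybenzaldehyde
Product: 4 2-(3-chlorophenoxy)-4-ethenyl-1-methoxybenzene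
Conditions: Ph3PCH3Br, KOtBu, THF, 0 °C to rt
Reagents that add atoms: methyltriphenylphosphonium bromide, C[P+](c1ccccc1)(c1ccccc1)c1ccccc1.[Br-]
Why: Wittig methylenation of a non-enolisable aryl aldehyde; the ethers and the aryl chloride are inert to the ylide.

Step 3
Reactants: 1 isovanillin; 5 4-bromophenylboronic acid
Product: 6 3-(4-bromophenoxy)-4-methoxybenzaldehyde
Conditions: 5 (2 equiv), Cu(OAc)2 (1 equiv), pyridine, 4 Å MS, CH2Cl2, air, rt
Reagents that add atoms: none
Why: Chan–Lam O-arylation as in step 1; copper at room temperature does not insert into the C–Br bond, so the bromide is kept for step 4.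

Step 4
Reactants: 4 2-(3-chlorophenoxy)-4-ethenyl-1-methoxybenzene; 6 3-(4-bromophenoxy)-4-methoxybenzaldehyde
Product: 8 3-[4-[2-[3-(3-chlorophenoxy)-4-methoxyphenyl]ethyl]phenoxy]-4-methoxybenzaldehyde, via alkylborane 7 (not isolated)
Conditions: 4 (slight excess), 9-BBN, THF, 0 °C to rt; then aq. K3PO4, 6, Pd(dppf)Cl2 (5 mol %), DMF, 60 °C
Reagents that add atoms: none
Why: 9-BBN adds to the styrene with boron at the terminal carbon, and the B-alkyl Suzuki–Miyaura coupling joins that carbon to ring B. With the dppf ligand, zerovalent palladium inserts into C–Br and leaves C–Cl alone. A slight excess of alkene over borane, with base added before 6, leaves no B–H to reduce the aldehyde.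

Step 5
Reactants: 8 3-[4-[2-[3-(3-chlorophenoxy)-4-methoxyphenyl]ethyl]phenoxy]-4-methoxybenzaldehyde
Product: 9 2-(3-chlorophenoxy)-4-[2-[4-(5-ethenyl-2-methoxyphenoxy)phenyl]ethyl]-1-methoxybenzene
Conditions: Ph3PCH3Br, KOtBu, THF, 0 °C to rt
Reagents that add atoms: methyltriphenylphosphonium bromide, C[P+](c1ccccc1)(c1ccccc1)c1ccccc1.[Br-]
Why: Wittig methylenation as in step 2; it places the vinyl group on ring A for the ring closure.

Step 6
Reactants: 9 2-(3-chlorophenoxy)-4-[2-[4-(5-ethenyl-2-methoxyphenoxy)phenyl]ethyl]-1-methoxybenzene
Product: 11 macrocyclic bis(methyl ether), via alkylborane 10 (not isolated)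
Conditions: 9-BBN, THF, rt; then slow addition to Pd(OAc)2 (10 mol %), SPhos (20 mol %), aq. K3PO4, THF, 65 °C, about 2 mM
Reagents that add atoms: none
Why: Intramolecular B-alkyl Suzuki–Miyaura coupling: the electron-rich biaryl phosphine lets zerovalent palladium insert into the meta-aryloxy C–Cl bond of ring D, and the tethered alkylborate transfers its CH2 to palladium. The 19-membered ring closes at an unhindered sp2–sp3 bond, and slow addition at high dilution favours ring closure over chain growth.

Step 7
Reactants: 11 macrocyclic bis(methyl ether)
Product: 12 macrocyclic bisphenol (hydroxyl at position 6 of ring A and position 4 of ring C)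
Conditions: BBr3, CH2Cl2, −78 °C to rt; then H2O
Reagents that add atoms: none
Why: Lewis-acid cleavage of aryl methyl ethers: bromide attacks the methyl group of the boron-complexed ether; the diaryl ethers have no sp3 carbon on oxygen and should survive.

Step 8
Reactants: 12 macrocyclic bisphenol
Product: 13 macrocyclic bis(N,N-diethylcarbamate) (hydrogen at position 1 of ring A and position 3 of ring C)
Conditions: NaH, ClCONEt2, THF, 0 °C to rt
Reagents that add atoms: N,N-diethylcarbamoyl chloride, CCN(CC)C(=O)Cl
Why: O-acylation of the two sodium phenoxides by the carbamoyl chloride; the sodium salts are used because each phenol has an ortho aryloxy group.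

Step 9
Reactants: 13 macrocyclic bis(N,N-diethylcarbamate)
Product: 16 macrocyclic bis(N,N-diethylcarbamate) bearing hydroxyl groups at position 1 of ring A and position 3 of ring C, via dilithio species 14 (not isolated), via bis(dimethyl boronate) 15 (not isolated)
Conditions: sec-BuLi (2.6 equiv), TMEDA, THF, −78 °C; B(OMe)3, −78 to 0 °C; AcOH, 30% H2O2, 0 °C to rt
Reagents that add atoms: hydrogen peroxide, OO
Why: Directed ortho-metalation: the carbamate carbonyl binds the sec-BuLi–TMEDA aggregate and the base removes the adjacent ring hydrogen, once on ring A and once on ring C, to give 14. B(OMe)3 turns each aryllithium into a borate and then the dimethyl boronate 15; hydroperoxide adds to boron, the aryl group shifts from boron to oxygen, and hydrolysis releases the phenol. The closest known reaction type is the ortho-lithiation, borylation and oxidation of aryl O-diethylcarbamates to catechol monocarbamates. No ring is closed and no stereocentre is formed. The step needs site selectivity, and the substrate supplies it: each carbamate has one ortho hydrogen only, the carbamate outranks the diaryl ether oxygens as a director, and the benzylic CH2 groups are para to the carbamates, out of reach of lateral metalation. Keeping the dianion at −78 °C until the borate is in prevents the anionic Fries shift of the carbamoyl group to carbon. The oxidation is buffered with acetic acid and not run in hydroxide, so the new phenol is never a phenoxide that could take over the neighbouring carbamoyl group or be oxidised further.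

Step 10
Reactants: 16 macrocyclic bis(N,N-diethylcarbamate) bearing hydroxyl groups at position 1 of ring A and position 3 of ring C
Product: 17 target macrocyclic bis(catechol)
Conditions: LiAlH4 (excess), THF, reflux, Ar; then degassed aq. HCl, 0 °C
Reagents that add atoms: none
Why: Reductive cleavage of aryl carbamates: hydride adds to the carbonyl, the tetrahedral intermediate expels the aryloxide, and the formamide left behind is reduced to the amine. The acidic, oxygen-free work-up should deliver the tetraphenol without quinone formation.

## Compound list

1 | isovanillin (3-hydroxy-4-methoxybenzaldehyde) | COc1ccc(C=O)cc1O | starting material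
2 | 3-chlorophenylboronic acid | OB(O)c1cccc(Cl)c1 | starting material
3 | 3-(3-chlorophenoxy)-4-methoxybenzaldehyde | COc1ccc(C=O)cc1Oc1cccc(Cl)c1 | intermediate
4 | 2-(3-chlorophenoxy)-4-ethenyl-1-methoxybenzene | COc1ccc(C=C)cc1Oc1cccc(Cl)c1 | intermediate
5 | 4-bromophenylboronic acid | OB(O)c1ccc(Br)cc1 | starting material
6 | 3-(4-bromophenoxy)-4-methoxybenzaldehyde | COc1ccc(C=O)cc1Oc1ccc(Br)cc1 | intermediate
7 | 9-[2-[3-(3-chlorophenoxy)-4-methoxyphenyl]ethyl]-9-borabicyclo[3.3.1]nonane | COc1ccc(CCB2C3CCCC2CCC3)cc1Oc1cccc(Cl)c1 | intermediate (not isolated)
8 | 3-[4-[2-[3-(3-chlorophenoxy)-4-methoxyphenyl]ethyl]phenoxy]-4-methoxybenzaldehyde | COc1ccc(C=O)cc1Oc1ccc(CCc2ccc(OC)c(Oc3cccc(Cl)c3)c2)cc1 | intermediate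
9 | 2-(3-chlorophenoxy)-4-[2-[4-(5-ethenyl-2-methoxyphenoxy)phenyl]ethyl]-1-methoxybenzene | COc1ccc(C=C)cc1Oc1ccc(CCc2ccc(OC)c(Oc3cccc(Cl)c3)c2)cc1 | intermediate
10 | 9-BBN adduct of 9, boron on the terminal carbon of the former vinyl group | COc1ccc(CCB2C3CCCC2CCC3)cc1Oc1ccc(CCc2ccc(OC)c(Oc3cccc(Cl)c3)c2)cc1 | intermediate (not isolated)
11 | macrocyclic bis(methyl ether): 19-membered ring A–O–ring B–CH2CH2–ring C–O–ring D–CH2CH2, OMe at position 6 of ring A and position 4 of ring C | c1cc2cc(c1OC)Oc1ccc(cc1)CCc1ccc(OC)c(c1)Oc1cccc(c1)CC2 | intermediate
12 | macrocyclic bisphenol: OH at position 6 of ring A and position 4 of ring C | c1cc2cc(c1O)Oc1ccc(cc1)CCc1ccc(O)c(c1)Oc1cccc(c1)CC2 | intermediate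
13 | macrocyclic bis(N,N-diethylcarbamate), H at position 1 of ring A and position 3 of ring C | c1cc2cc(c1OC(=O)N(CC)CC)Oc1ccc(cc1)CCc1ccc(OC(=O)N(CC)CC)c(c1)Oc1cccc(c1)CC2 | intermediate
14 | dilithio species, Li at position 1 of ring A and position 3 of ring C | [Li]c1cc2cc(c1OC(=O)N(CC)CC)Oc1ccc(cc1)CCc1cc([Li])c(OC(=O)N(CC)CC)c(c1)Oc1cccc(c1)CC2 | intermediate (not isolated)
15 | bis(dimethyl boronate), B(OMe)2 at position 1 of ring A and position 3 of ring C | COB(OC)c1cc2cc(c1OC(=O)N(CC)CC)Oc1ccc(cc1)CCc1cc(B(OC)OC)c(OC(=O)N(CC)CC)c(c1)Oc1cccc(c1)CC2 | intermediate (not isolated)
16 | macrocyclic bis(N,N-diethylcarbamate) with OH at position 1 of ring A and position 3 of ring C | Oc1cc2cc(c1OC(=O)N(CC)CC)Oc1ccc(cc1)CCc1cc(O)c(OC(=O)N(CC)CC)c(c1)Oc1cccc(c1)CC2 | intermediate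
17 | target macrocyclic bis(catechol), CNP0511668.0 | Oc1cc2cc(c1O)Oc1ccc(cc1)CCc1cc(O)c(O)c(c1)Oc1cccc(c1)CC2 | target

## Step count and least certain steps

Total step count: 10. Longest linear sequence: 9 steps (steps 1, 2, 4, 5, 6, 7, 8, 9, 10).

**Step 9 (key step).**
- What may go wrong: incomplete second lithiation, so that only one ring is oxygenated; competing deprotonation next to the diaryl ether oxygens of rings B and D; carbamoyl migration to carbon if the dianion warms before the borate is added; poor solubility of the macrocycle at −78 °C, which would slow metalation and invite all of these.
- Fallback: it sets out from bisphenol 12 and avoids organolithium chemistry. Magnesium-mediated ortho-formylation (MgCl2, Et3N, paraformaldehyde, MeCN, reflux) can attack only the one free ortho carbon of each phenol and should give the macrocyclic bis(salicylaldehyde) F1. Dakin oxidation of F1 (H2O2 with catalytic acid, under argon) replaces each formyl group by a hydroxyl and comes back to the route at 17.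

**Step 6.**
- What may go wrong: intermolecular coupling outrunning ring closure, giving oligomers; slow insertion of palladium into the C–Cl bond, so that the alkylborane is lost by protodeboronation or β-hydride elimination.
- Fallback: it sets out from 9 and closes the ring by olefin metathesis. Suzuki vinylation of the chloride (K[CH2=CHBF3], Pd(OAc)2, SPhos, Cs2CO3, THF/H2O) should give the bis(styrene) F2. Ring-closing metathesis with the second-generation Grubbs catalyst at high dilution should give the macrocyclic stilbene F3 (either alkene geometry) with loss of ethylene. Hydrogenation of F3 (H2, Pd/C) comes back to the route at 11.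

**Step 4.**
- What may go wrong: reduction of the aldehyde of 6 by residual B–H or by hydride transfer from the alkylborane; slow transmetalation, leaving the bromide to be reduced or homocoupled.
- Fallback: it sets out from 6 and masks the aldehyde. Ethylene glycol with TsOH in toluene under water removal should give the dioxolane F4, 2-[3-(4-bromophenoxy)-4-methoxyphenyl]-1,3-dioxolane. Coupling of F4 with alkylborane 7 under the conditions of step 4 should give the coupled dioxolane F5, and aqueous HCl in THF comes back to the route at 8.

**Step 10.**
- What may go wrong: incomplete reduction, because the aluminium phenoxide formed next to each carbamate lowers its reactivity and the solubility of the intermediate; oxidation of the catecholate to an ortho-quinone during work-up.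
- Fallback: it sets out from 12 and uses a directing group that leaves under acid. Methoxymethylation (MOMCl, iPr2NEt, CH2Cl2) should give the bis(methoxymethyl ether) F6. Ortho-lithiation (n-BuLi, TMEDA, THF, 0 °C), B(OMe)3 and H2O2 should give the hydroxylated bis(methoxymethyl ether) F7. HCl in methanol comes back to the route at 17.

## Further compounds

F1 | step 9 | macrocyclic bis(salicylaldehyde), CHO at position 1 of ring A and position 3 of ring C | O=Cc1cc2cc(c1O)Oc1ccc(cc1)CCc1cc(C=O)c(O)c(c1)Oc1cccc(c1)CC2
F2 | step 6 | bis(styrene): 4-[2-[4-(5-ethenyl-2-methoxyphenoxy)phenyl]ethyl]-2-(3-ethenylphenoxy)-1-methoxybenzene | COc1ccc(C=C)cc1Oc1ccc(CCc2ccc(OC)c(Oc3cccc(C=C)c3)c2)cc1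
F3 | step 6 | macrocyclic stilbene, CH=CH in place of bridge 2, alkene geometry not defined | c1cc2cc(c1OC)Oc1ccc(cc1)CCc1ccc(OC)c(c1)Oc1cccc(c1)C=C2
F4 | step 4 | 2-[3-(4-bromophenoxy)-4-methoxyphenyl]-1,3-dioxolane | COc1ccc(C2OCCO2)cc1Oc1ccc(Br)cc1
F5 | step 4 | dioxolane of aldehyde 8 | COc1ccc(C2OCCO2)cc1Oc1ccc(CCc2ccc(OC)c(Oc3cccc(Cl)c3)c2)cc1
F6 | step 10 | macrocyclic bis(methoxymethyl ether) | c1cc2cc(c1OCOC)Oc1ccc(cc1)CCc1ccc(OCOC)c(c1)Oc1cccc(c1)CC2
F7 | step 10 | macrocyclic bis(methoxymethyl ether) with OH at position 1 of ring A and position 3 of ring C | Oc1cc2cc(c1OCOC)Oc1ccc(cc1)CCc1cc(O)c(OCOC)c(c1)Oc1cccc(c1)CC2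
A1 | alternative 1 | methyl 3-(4-bromophenoxy)-5-hydroxy-4-methoxybenzoate | COC(=O)c1cc(O)c(OC)c(c1)Oc1ccc(Br)cc1
A2 | alternative 1 | 3-(4-bromophenoxy)-4-methoxyfuran | COc1cocc1Oc1ccc(Br)cc1
A3 | alternative 1 | methyl propiolate | COC(=O)C#C
A4 | alternative 1 | 7-oxabicyclo[2.2.1]hepta-2,5-diene adduct of A2 and A3, racemic | COC(=O)C1=CC2OC1C(Oc1ccc(Br)cc1)=C2OC
A5 | alternative 2 | macrocyclic diaryl ether with OH at position 6 and Br at position 1 of ring A and two chlorines on ring B | Brc1cc2cc(c1O)Oc1c(Cl)cc(cc1Cl)CCc1cc(OC)c(OC)c(c1)Oc1cccc(c1)CC2
A6 | alternative 2 | seco bis(halophenol) | Oc1c(Br)cc(cc1Br)CCc1cccc(c1)Oc1cc(CCc2cc(Cl)c(O)c(Cl)c2)cc(OC)c1OC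
A7 | alternative 2 | macrocyclic bromo dienone, racemic | BrC1=CC2=CC(Br)(C1=O)Oc1c(Cl)cc(cc1Cl)CCc1cc(OC)c(OC)c(c1)Oc1cccc(c1)CC2
A8 | alternative 3 | methyl 4-aryloxybenzoate containing rings A, B and D | COC(=O)c1ccc(cc1)Oc1cc(cc(OC)c1OC)CCc1cccc(OCc2ccccc2)c1
A9 | alternative 3 | aryl ethynyl ether of the ring A phenol | C#COc1cc(cc(OC)c1OC)CCc1cccc(OCc2ccccc2)c1
A10 | alternative 3 | methyl coumalate | COC(=O)C1=COC(=O)C=C1
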